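Ring A (C1–C10) is not cyclised but unveiled. The Z olefin C4=C5 and the C8 oxygen are traced back to a cis-fused bicyclo[5.3.0]decane in which C4 and C8 are joined, C8 bears a tertiary hydroxyl and C5 a mesylate cis to C3. A single base-induced Grob fragmentation breaks C4–C8, creates the C8 ketone and the Z alkene, and releases the ten-membered ring with the cis oxirane (ring C, on C1/C10) and the C3, C6 and C7 stereocentres already set. The bicycle is built from 2-methylcyclopentane-1,3-dione by ring-closing metathesis; lactone ring B, the C13 methylene and the epoxyangelate follow the fragmentation.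

Key step: step 23

Remark: atoms carry the numbering of the target (C1–C15) in every intermediate; C6–O is carried as a TBS ether and only C12–O as a TES ether, so that the primary ether alone can be oxidised after the fragmentation.

Step 1
Reactants: 1 angelic acid
Product: 2 angelyl alcohol
Conditions: LiAlH4, Et2O, 0 °C
Reagents that add atoms: none
Why: Hydride reduction of the conjugated acid at low temperature should reduce only the carboxyl group and keep the Z alkene, giving the allylic alcohol needed for a directed epoxidation.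

Step 2
Reactants: 2 angelyl alcohol
Product: 3 (2S,3R)-epoxy alcohol
Conditions: Ti(OiPr)4 (cat.), L-(+)-diethyl tartrate (cat.), t-BuOOH, 4 Å molecular sieves, CH2Cl2, −20 °C
Reagents that add atoms: tert-butyl hydroperoxide CC(C)(C)OO
Why: Sharpless asymmetric epoxidation with the L-(+)-tartrate should deliver oxygen to the face that gives the (2S,3R) epoxy alcohol from this (Z)-trisubstituted allylic alcohol, which sets both oxirane stereocentres of the side chain.

Step 3
Reactants: 3 (2S,3R)-epoxy alcohol
Product: 4 (2R,3R)-epoxyangelic acid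
Conditions: RuCl3 (cat.), NaIO4, CCl4/MeCN/H2O, rt
Reagents that add atoms: sodium periodate [Na+].[O-]I(=O)(=O)=O; water O
Why: Ruthenium tetroxide formed in situ should oxidise the primary alcohol to the acid without touching the oxirane carbons (the C2 descriptor becomes R only through the change of priorities).

Step 4
Reactants: 5 2-methylcyclopentane-1,3-dione; 6 allyl bromide
Product: 7 2-allyl-2-methylcyclopentane-1,3-dione
Conditions: NaOH, H2O, rt
Reagents that add atoms: none
Why: C-Alkylation of the 1,3-dione enolate with the allylic bromide in water should create the quaternary carbon that becomes C4 (with C15), the allyl CH2 being the future C3.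

Step 5
Reactants: 7 2-allyl-2-methylcyclopentane-1,3-dione
Product: 8 (2R,3R)-hydroxy ketone
Conditions: (S)-2-methyl-CBS-oxazaborolidine (cat.), BH3·SMe2, THF, −30 °C
Reagents that add atoms: none
Why: Corey–Bakshi–Shibata reduction should desymmetrise the dione, the catalyst fixing the carbinol as R and hydride entering anti to the larger allyl group, so that the hydroxyl (C5–O) ends up cis to the allyl group and C4 and C5 are set together.

Step 6
Reactants: 8 (2R,3R)-hydroxy ketone
Product: 9 C5 TES ether
Conditions: Et3SiCl, imidazole, DMF, 0 °C → rt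
Reagents that add atoms: chlorotriethylsilane CC[Si](Cl)(CC)CC
Why: Silylation gives a C5 ether that is a poor leaving group in the coming enone and boron chemistry and can later be removed in the presence of TBS ethers.

Step 7
Reactants: 9 C5 TES ether
Product: 10 propenyl ketone
Conditions: RuHCl(CO)(PPh3)3 (cat.), toluene, 80 °C
Reagents that add atoms: none
Why: Ruthenium-hydride-catalysed alkene isomerisation should move the terminal double bond into the (E)-propenyl position, so that a later cleavage leaves exactly one carbon (C3) on C4.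

Step 8
Reactants: 10 propenyl ketone
Product: 12 cyclopentenone, via TMS enol ether 11 (not isolated)
Conditions: Me3SiOTf, Et3N, CH2Cl2, 0 °C; then Pd(OAc)2, MeCN, rt
Reagents that add atoms: none
Why: Saegusa–Ito oxidation should work because the ketone can enolise only toward C7 (C4 is quaternary) and palladium diacetate dehydrogenates the silyl enol ether to the C6=C7 enone.

Step 9
Reactants: 12 cyclopentenone
Product: 14 C6 hydroxy ketone, via C6 boronate 13 (not isolated)
Conditions: CuCl (cat.), Xantphos (cat.), NaOtBu (cat.), B2pin2, MeOH, THF, rt; then NaBO3·4H2O, THF/H2O, rt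
Reagents that add atoms: sodium perborate [Na+].[Na+].O[B-]1(O)OO[B-](O)(O)OO1
Why: Copper-catalysed conjugate borylation should add boron to C6 anti to the neighbouring C5 silyloxy group and perborate oxidation replaces boron by hydroxyl with retention, so that C6–OH is trans to C5–O.

Step 10
Reactants: 14 C6 hydroxy ketone; 15 tert-butyl bromoacetate
Product: 16 C7-alkylated hydroxy ketone
Conditions: LiN(iPr)2 (2.2 equiv), THF, −78 °C; then 15, −78 → −40 °C
Reagents that add atoms: none
Why: The alkoxide–enolate dianion (C7 is the only enolisable position and the β-alkoxide cannot be expelled) should be alkylated anti to the C6 alkoxide as in a Fráter–Seebach alkylation, placing the C11–C12 arm trans to C6–O.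

Step 11
Reactants: 16 C7-alkylated hydroxy ketone
Product: 17 exocyclic alkene
Conditions: Zn, CH2Br2, TiCl4, THF/CH2Cl2, 0 °C → rt
Reagents that add atoms: dibromomethane BrCBr
Why: Takai–Lombardo methylenation is non-basic, so the epimerisable C7 centre, the β-hydroxy ketone and the tert-butyl ester should survive while the hindered ketone becomes the C8=C9 alkene.

Step 12
Reactants: 17 exocyclic alkene
Product: 18 spiro epoxide
Conditions: VO(acac)2 (cat.), t-BuOOH, CH2Cl2, rt
Reagents that add atoms: tert-butyl hydroperoxide CC(C)(C)OO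
Why: Vanadium-catalysed epoxidation directed by the homoallylic C6 hydroxyl should deliver oxygen to the alkene face cis to C6–O, which is also the open face next to the C4 methyl and C7–H, so that C8 is set with its oxygen cis to the C4 methyl while the undirected propenyl group stays intact.

Step 13
Reactants: 18 spiro epoxide
Product: 19 C3 aldehyde
Conditions: OsO4 (cat.), NaIO4, 2,6-lutidine, dioxane/H2O, rt
Reagents that add atoms: sodium periodate [Na+].[O-]I(=O)(=O)=O
Why: Johnson–Lemieux oxidation (dihydroxylation and periodate cleavage) of the only remaining alkene should give the neopentyl C3 aldehyde under buffered conditions that spare the epoxide.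

Step 14
Reactants: 19 C3 aldehyde
Product: 20 (3S)-homoallylic alcohol
Conditions: (−)-Ipc2BOMe (2.5 equiv), allylMgBr, Et2O, −78 °C → rt; then 19, −78 °C; then NaBO3·4H2O, THF/H2O, rt
Reagents that add atoms: allylmagnesium bromide C=CC[Mg]Br
Why: Brown allylation through a chair transition state under control of the isopinocampheyl groups derived from (+)-α-pinene should give the (3S) carbinol, as it does with other α-quaternary aldehydes, and it adds C2 and C1.

Step 15
Reactants: 20 (3S)-homoallylic alcohol
Product: 22 C8 TMS ether diene, via tris-TMS ether 21 (not isolated)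
Conditions: isopropenylMgBr (excess), CuI (cat.), THF, −30 → 0 °C; then Me3SiCl, Et3N, 0 °C → rt; then K2CO3, MeOH, 0 °C
Reagents that add atoms: isopropenylmagnesium bromide CC(=C)[Mg]Br; chlorotrimethylsilane C[Si](C)(C)Cl
Why: Copper-catalysed Grignard opening of the spiro epoxide at its CH2 carbon (SN2, C8 untouched) should install the methallyl group (C9, C10, C14) cis to the C3 chain, and silylation of all three alkoxides followed by brief methanolysis, which removes only the two secondary TMS ethers, leaves the tertiary C8 oxygen masked.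

Step 16
Reactants: 22 C8 TMS ether diene
Product: 23 hydroazulene diol
Conditions: second-generation Grubbs catalyst (cat.), CH2Cl2, 40 °C
Reagents that add atoms: none
Why: Ring-closing metathesis between the monosubstituted and the 1,1-disubstituted alkene, held cis on C4 and C8, should close the cycloheptene (C1=C10) with loss of ethylene and give the cis-fused bicyclo[5.3.0]decene.

Step 17
Reactants: 23 hydroazulene diol
Product: 24 hydroazulene epoxide
Conditions: VO(acac)2 (cat.), t-BuOOH, CH2Cl2, 0 °C → rt
Reagents that add atoms: tert-butyl hydroperoxide CC(C)(C)OO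
Why: Vanadium-catalysed epoxidation directed by the free homoallylic C3 hydroxyl, with the competing C8 oxygen masked as its TMS ether, should place the oxirane on the C1=C10 face cis to C3–O and so set C1 and C10.

Step 18
Reactants: 24 hydroazulene epoxide
Product: 25 bis-TBS ether
Conditions: tBuMe2SiOTf, 2,6-lutidine, CH2Cl2, −78 → −40 °C
Reagents that add atoms: tert-butyldimethylsilyl triflate CC(C)(C)[Si](C)(C)OS(=O)(=O)C(F)(F)F
Why: Silylation at low temperature with a hindered base should cap the two secondary hydroxyls (C3 and C6) as robust TBS ethers without opening the epoxide.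

Step 19
Reactants: 25 bis-TBS ether
Product: 26 C12 alcohol
Conditions: iBu2AlH, CH2Cl2, −78 → −20 °C
Reagents that add atoms: none
Why: Hydride reduction of the tert-butyl ester, the only reducible group while every hydroxyl is silylated, should give the primary C12 alcohol at temperatures at which the trisubstituted epoxide is not opened.

Step 20
Reactants: 26 C12 alcohol
Product: 27 triol
Conditions: HF·pyridine, pyridine, THF, 0 °C
Reagents that add atoms: none
Why: Buffered HF·pyridine should cleave the tertiary TMS ether and the secondary TES ether far faster than the two hindered secondary TBS ethers (selective desilylation), freeing C8–OH and C5–OH.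

Step 21
Reactants: 27 triol
Product: 28 C12 TES ether
Conditions: Et3SiCl (1.05 equiv), imidazole, CH2Cl2, −78 → −40 °C
Reagents that add atoms: chlorotriethylsilane CC[Si](Cl)(CC)CC
Why: Selective silylation should take the primary C12 hydroxyl only, because C5–OH is a neopentyl secondary and C8–OH a tertiary alcohol.

Step 22
Reactants: 28 C12 TES ether
Product: 29 hydroxy mesylate
Conditions: MeSO2Cl, Et3N, CH2Cl2, 0 °C
Reagents that add atoms: methanesulfonyl chloride CS(=O)(=O)Cl
Why: Sulfonylation through the sulfene should convert the hindered secondary C5 hydroxyl into the mesylate while the tertiary C8 hydroxyl stays free and, without a strong base, does not yet fragment.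

Step 23
Reactants: 29 hydroxy mesylate
Product: 30 Z cyclodecenone epoxide
Conditions: KN(SiMe3)2 (1.05 equiv), THF, −78 → 0 °C; pH 7 buffer
Reagents that add atoms: none
Why: Deprotonation of the tertiary C8 hydroxyl gives an alkoxide whose lone pair pushes into the C4–C8 bond while the C5–O bond ionises, a concerted Grob (Wharton-type) fragmentation of a 1,3-diol monosulfonate, whose closest precedent is the opening of bicyclic hydroxy sulfonates to medium-ring unsaturated ketones. No ring is closed by bond formation: ring A arises in a ring-expanding mode, by cleavage of the bond shared by the five- and seven-membered rings, so no ten-membered cyclisation is needed. No stereocentre is created, and C1, C3, C6, C7 and C10 with the cis oxirane are carried over unchanged. The step needs Z geometry at C4=C5, which is fixed because the mesylate is cis to the C4–C3 bond: when C5–O is anti-periplanar to C4–C8 (possible in the flexible cis-fused bicycle, where the mesylate can become pseudo-equatorial), C3 and C6 are syn-clinal and end up cis. It also needs fragmentation to outrun other pathways: C6–O is silylated and C6–H is cis to the mesylate, so neither epoxide closure nor anti elimination can compete, and one equivalent of base at low temperature leaves nothing to open the β,γ-epoxy ketone or to expel the C6 silyloxy group.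

Step 24
Reactants: 30 Z cyclodecenone epoxide
Product: 31 (8R)-alcohol
Conditions: (S)-2-methyl-CBS-oxazaborolidine (cat.), catecholborane, toluene, −78 → −40 °C
Reagents that add atoms: none
Why: Corey–Bakshi–Shibata reduction under reagent control, with the branched C7 side acting as the large group and C9H2 as the small one, should give the (8R) carbinol under neutral conditions that spare the base-sensitive ketone.

Step 25
Reactants: 31 (8R)-alcohol; 4 (2R,3R)-epoxyangelic acid
Product: 33 C8 epoxyangelate, via mixed anhydride 32 (not isolated)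
Conditions: 4, 2,4,6-trichlorobenzoyl chloride, Et3N, THF, rt; then 31, DMAP, toluene, rt
Reagents that add atoms: none
Why: Yamaguchi esterification should acylate the hindered secondary C8 hydroxyl with the α-quaternary acid, which has no α-hydrogen and so cannot epimerise, with retention at C8.

Step 26
Reactants: 33 C8 epoxyangelate
Product: 34 C12 aldehyde
Conditions: (COCl)2, DMSO, CH2Cl2, −78 °C; then Et3N, −78 → −20 °C
Reagents that add atoms: none
Why: Under Swern conditions a primary TES ether is cleaved and oxidised directly to the aldehyde while secondary TBS ethers, esters and epoxides are left alone.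

Step 27
Reactants: 34 C12 aldehyde
Product: 36 α-methylene aldehyde, via Mannich base 35 (not isolated)
Conditions: [Me2N=CH2]I, Et3N, CH2Cl2, rt
Reagents that add atoms: dimethylmethyleneammonium iodide C[N+](C)=C.[I-]
Why: Mannich α-methylenation of the aldehyde with Eschenmoser's salt and amine-induced elimination should introduce C13 on C11 without any strong base, so the C8 ester, both oxiranes and C7 are not endangered.

Step 28
Reactants: 36 α-methylene aldehyde
Product: 37 α-methylene acid
Conditions: NaClO2, NaH2PO4, 2-methyl-2-butene, t-BuOH/H2O, 0 °C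
Reagents that add atoms: sodium chlorite [Na+].[O-]Cl=O
Why: Pinnick oxidation should convert the enal into the acrylic acid, the scavenger alkene protecting the C4=C5 bond from hypochlorite.

Step 29
Reactants: 37 α-methylene acid
Product: 39 target CNP0268255.3, via dihydroxy acid 38 (not isolated)
Conditions: HF·pyridine, pyridine, THF, 0 °C → rt
Reagents that add atoms: none
Why: Buffered HF·pyridine should cleave both secondary TBS ethers, and the freed C6 hydroxyl, the only one that can reach C12 in a five-membered ring now that C8–O is acylated, lactonises with the acid to close ring B trans-fused and give the target.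

Compound list
1 | angelic acid, (Z)-2-methylbut-2-enoic acid | C/C=C(/C)C(=O)O | starting material
2 | angelyl alcohol, (Z)-2-methylbut-2-en-1-ol | C/C=C(/C)CO | intermediate
3 | [(2S,3R)-2,3-dimethyloxiran-2-yl]methanol | OC[C@]1(C)O[C@@H]1C | intermediate
4 | (2R,3R)-2,3-dimethyloxirane-2-carboxylic acid (epoxyangelic acid) | OC(=O)[C@]1(C)O[C@@H]1C | intermediate
5 | 2-methylcyclopentane-1,3-dione | CC1C(=O)CCC1=O | starting material
6 | allyl bromide | C=CCBr | starting material
7 | 2-allyl-2-methylcyclopentane-1,3-dione | C=CCC1(C)C(=O)CCC1=O | intermediate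
8 | (2R,3R)-2-allyl-3-hydroxy-2-methylcyclopentan-1-one, hydroxyl cis to allyl | C=CC[C@@]1(C)C(=O)CC[C@H]1O | intermediate
9 | (2R,3R)-2-allyl-2-methyl-3-(triethylsilyloxy)cyclopentan-1-one | C=CC[C@@]1(C)C(=O)CC[C@H]1O[Si](CC)(CC)CC | intermediate
10 | (2R,3R)-2-methyl-2-[(E)-prop-1-enyl]-3-(triethylsilyloxy)cyclopentan-1-one | C/C=C/[C@@]1(C)C(=O)CC[C@H]1O[Si](CC)(CC)CC | intermediate
11 | trimethylsilyl enol ether of 10 (C7=C8 enol ether) | C/C=C/[C@@]1(C)C(O[Si](C)(C)C)=CC[C@H]1O[Si](CC)(CC)CC | intermediate
12 | (4R,5R)-5-methyl-5-[(E)-prop-1-enyl]-4-(triethylsilyloxy)cyclopent-2-en-1-one | C/C=C/[C@@]1(C)C(=O)C=C[C@H]1O[Si](CC)(CC)CC | intermediate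
13 | C6 pinacol boronate of the cyclopentanone, boron trans to C5–OTES | C/C=C/[C@@]1(C)C(=O)C[C@H](B2OC(C)(C)C(C)(C)O2)[C@H]1O[Si](CC)(CC)CC | intermediate
14 | C6 hydroxy ketone, C6–OH trans to C5–OTES, propenyl cis to C5–OTES | C/C=C/[C@@]1(C)C(=O)C[C@H](O)[C@H]1O[Si](CC)(CC)CC | intermediate
15 | tert-butyl bromoacetate | CC(C)(C)OC(=O)CBr | starting material
16 | C7-alkylated hydroxy ketone, tert-butyl acetate arm on C7 trans to C6–OH and cis to C5–OTES | C/C=C/[C@@]1(C)C(=O)[C@@H](CC(=O)OC(C)(C)C)[C@H](O)[C@H]1O[Si](CC)(CC)CC | intermediate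
17 | C8 exocyclic methylene compound derived from 16 | C/C=C/[C@@]1(C)C(=C)[C@@H](CC(=O)OC(C)(C)C)[C@H](O)[C@H]1O[Si](CC)(CC)CC | intermediate
18 | spiro epoxide (C8–C9 oxirane), oxirane oxygen cis to C6–OH and to the C4 methyl | C/C=C/[C@@]1(C)[C@@]2(CO2)[C@@H](CC(=O)OC(C)(C)C)[C@H](O)[C@H]1O[Si](CC)(CC)CC | intermediate
19 | C3 aldehyde (formyl group on C4 in place of propenyl) | O=C[C@@]1(C)[C@@]2(CO2)[C@@H](CC(=O)OC(C)(C)C)[C@H](O)[C@H]1O[Si](CC)(CC)CC | intermediate
20 | (3S)-homoallylic alcohol, C4 bears (1S)-1-hydroxybut-3-enyl | C=CC[C@H](O)[C@@]1(C)[C@@]2(CO2)[C@@H](CC(=O)OC(C)(C)C)[C@H](O)[C@H]1O[Si](CC)(CC)CC | intermediate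
21 | tris(trimethylsilyl) ether of the methallyl carbinol (C3, C6 and C8 oxygens silylated) | C=CC[C@H](O[Si](C)(C)C)[C@@]1(C)[C@](CC(C)=C)(O[Si](C)(C)C)[C@@H](CC(=O)OC(C)(C)C)[C@H](O[Si](C)(C)C)[C@H]1O[Si](CC)(CC)CC | intermediate
22 | diene diol with C8–OTMS, methallyl on C8 cis to the C3 chain, free C3–OH and C6–OH | C=CC[C@H](O)[C@@]1(C)[C@](CC(C)=C)(O[Si](C)(C)C)[C@@H](CC(=O)OC(C)(C)C)[C@H](O)[C@H]1O[Si](CC)(CC)CC | intermediate
23 | cis-fused bicyclo[5.3.0]dec-1(10)-ene (hydroazulene) diol, C8–OTMS cis to the C4 methyl | C[C@]12[C@@H](O)CC=C(C)C[C@@]1(O[Si](C)(C)C)[C@@H](CC(=O)OC(C)(C)C)[C@H](O)[C@H]2O[Si](CC)(CC)CC | intermediate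
24 | hydroazulene 1,10-epoxide, oxirane cis to C3–OH | C[C@]12[C@@H](O)C[C@H]3O[C@@]3(C)C[C@@]1(O[Si](C)(C)C)[C@@H](CC(=O)OC(C)(C)C)[C@H](O)[C@H]2O[Si](CC)(CC)CC | intermediate
25 | bis-TBS ether of 24 (C3–OTBS, C6–OTBS, C5–OTES, C8–OTMS) | C[C@]12[C@@H](O[Si](C)(C)C(C)(C)C)C[C@H]3O[C@@]3(C)C[C@@]1(O[Si](C)(C)C)[C@@H](CC(=O)OC(C)(C)C)[C@H](O[Si](C)(C)C(C)(C)C)[C@H]2O[Si](CC)(CC)CC | intermediate
26 | C12 primary alcohol (2-hydroxyethyl on C7) | C[C@]12[C@@H](O[Si](C)(C)C(C)(C)C)C[C@H]3O[C@@]3(C)C[C@@]1(O[Si](C)(C)C)[C@@H](CCO)[C@H](O[Si](C)(C)C(C)(C)C)[C@H]2O[Si](CC)(CC)CC | intermediate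
27 | triol with free C5–OH, C8–OH and C12–OH | C[C@]12[C@@H](O[Si](C)(C)C(C)(C)C)C[C@H]3O[C@@]3(C)C[C@@]1(O)[C@@H](CCO)[C@H](O[Si](C)(C)C(C)(C)C)[C@H]2O | intermediate
28 | C12 TES ether with free C5–OH and C8–OH | C[C@]12[C@@H](O[Si](C)(C)C(C)(C)C)C[C@H]3O[C@@]3(C)C[C@@]1(O)[C@@H](CCO[Si](CC)(CC)CC)[C@H](O[Si](C)(C)C(C)(C)C)[C@H]2O | intermediate
29 | hydroazulene hydroxy mesylate (fragmentation precursor), C5–OMs cis to C3 and trans to C6–OTBS, C8–OH cis to the C4 methyl | C[C@]12[C@@H](O[Si](C)(C)C(C)(C)C)C[C@H]3O[C@@]3(C)C[C@@]1(O)[C@@H](CCO[Si](CC)(CC)CC)[C@H](O[Si](C)(C)C(C)(C)C)[C@H]2OS(C)(=O)=O | intermediate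
30 | Z cyclodecenone epoxide (C8 ketone, C4=C5 Z, 1,10-oxirane, C3–OTBS, C6–OTBS, C12–OTES) | O=C1C[C@]2(C)O[C@@H]2C[C@H](O[Si](C)(C)C(C)(C)C)/C(C)=C\[C@@H](O[Si](C)(C)C(C)(C)C)[C@@H]1CCO[Si](CC)(CC)CC | intermediate
31 | (8R)-alcohol, C8–OH cis to the C7 side chain | O[C@@H]1C[C@]2(C)O[C@@H]2C[C@H](O[Si](C)(C)C(C)(C)C)/C(C)=C\[C@@H](O[Si](C)(C)C(C)(C)C)[C@@H]1CCO[Si](CC)(CC)CC | intermediate
32 | mixed anhydride of 4 and 2,4,6-trichlorobenzoic acid | C[C@H]1O[C@@]1(C)C(=O)OC(=O)c2c(Cl)cc(Cl)cc2Cl | intermediate
33 | C8 (2R,3R)-epoxyangelate | O=C([C@]3(C)O[C@@H]3C)O[C@@H]1C[C@]2(C)O[C@@H]2C[C@H](O[Si](C)(C)C(C)(C)C)/C(C)=C\[C@@H](O[Si](C)(C)C(C)(C)C)[C@@H]1CCO[Si](CC)(CC)CC | intermediate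
34 | C12 aldehyde | O=C([C@]3(C)O[C@@H]3C)O[C@@H]1C[C@]2(C)O[C@@H]2C[C@H](O[Si](C)(C)C(C)(C)C)/C(C)=C\[C@@H](O[Si](C)(C)C(C)(C)C)[C@@H]1CC=O | intermediate
35 | Mannich base, dimethylaminomethyl group on C11 (C11 epimers) | O=C([C@]3(C)O[C@@H]3C)O[C@@H]1C[C@]2(C)O[C@@H]2C[C@H](O[Si](C)(C)C(C)(C)C)/C(C)=C\[C@@H](O[Si](C)(C)C(C)(C)C)[C@@H]1C(CN(C)C)C=O | intermediate
36 | α-methylene aldehyde (C11=C13, C12 aldehyde) | O=C([C@]3(C)O[C@@H]3C)O[C@@H]1C[C@]2(C)O[C@@H]2C[C@H](O[Si](C)(C)C(C)(C)C)/C(C)=C\[C@@H](O[Si](C)(C)C(C)(C)C)[C@@H]1C(=C)C=O | intermediate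
37 | α-methylene acid (C12 carboxylic acid) | O=C([C@]3(C)O[C@@H]3C)O[C@@H]1C[C@]2(C)O[C@@H]2C[C@H](O[Si](C)(C)C(C)(C)C)/C(C)=C\[C@@H](O[Si](C)(C)C(C)(C)C)[C@@H]1C(=C)C(=O)O | intermediate
38 | dihydroxy acid (free C3–OH and C6–OH) | O=C([C@]3(C)O[C@@H]3C)O[C@@H]1C[C@]2(C)O[C@@H]2C[C@H](O)/C(C)=C\[C@@H](O)[C@@H]1C(=C)C(=O)O | intermediate
39 | CNP0268255.3, (1R,3S,6R,7R,8R,10S)-configured 1,10-epoxy-3-hydroxy-8-[(2R,3R)-epoxyangeloyloxy]germacra-4Z,11(13)-dien-6,12-olide | C=C1C(=O)O[C@@H]2/C=C(/C)[C@@H](O)C[C@H]3O[C@@]3(C)C[C@@H](OC(=O)[C@]3(C)O[C@@H]3C)[C@@H]12 | target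

Total step count: 29. Longest linear sequence: 26 steps (steps 4 to 29, from 2-methylcyclopentane-1,3-dione); acid 4 is made in steps 1 to 3 and enters at step 25.

Steps most likely to fail

Step 23. The new ketone is both a β,γ-epoxy and a β-silyloxy ketone, so any base left after the fragmentation could enolise it toward C9 or C7 and open the oxirane or expel the C6 silyloxy group. The fragmentation could also be slow if the mesylate does not reach the pseudo-equatorial position. The fallback moves the epoxidation behind the ring expansion; it sets out from 23 and comes back at 31. Silylation of 23 (tBuMe2SiOTf, 2,6-lutidine) would give bis-TBS cycloheptene F1, iBu2AlH reduction primary alcohol F2, HF·pyridine triol F3, selective silylation C12 TES ether F4 and mesylation olefinic hydroxy mesylate F5. Fragmentation with KN(SiMe3)2 would then give (1(10)Z,4Z)-cyclodecadienone F6, which holds no oxirane that base could open, and CBS reduction would give dienol F7. Epoxidation of F7 with VO(acac)2 and t-BuOOH, directed by the homoallylic C8 hydroxyl to the C1=C10 bond, should give 31.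

Step 24. Hydride delivery to a ketone in a flexible ten-membered ring may show poor facial selectivity, or the ring conformation may override the catalyst.

Step 10. The dianion may suffer O-alkylation, retro-aldol opening or migration of the C5 silyl group, and the trans selectivity at C7 may be incomplete. The fallback sets out from 12 and comes back at 16: α-iodination (I2, pyridine) would give 2-iodoenone F8, and Negishi-type coupling with the Reformatsky reagent BrZnCH2CO2tBu (Pd(PPh3)4 cat.) would give 2-substituted enone F9. Copper-catalysed conjugate borylation of F9, anti to C5–OTES and with protonation at C7 under thermodynamic control, would give trans boronate F10, and NaBO3 oxidation should then give 16.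

Further compounds
F1 | step 23 | bis-TBS ether of cycloheptene 23 | C[C@]12[C@@H](O[Si](C)(C)C(C)(C)C)CC=C(C)C[C@@]1(O[Si](C)(C)C)[C@@H](CC(=O)OC(C)(C)C)[C@H](O[Si](C)(C)C(C)(C)C)[C@H]2O[Si](CC)(CC)CC
F2 | step 23 | C12 primary alcohol of the cycloheptene series | C[C@]12[C@@H](O[Si](C)(C)C(C)(C)C)CC=C(C)C[C@@]1(O[Si](C)(C)C)[C@@H](CCO)[C@H](O[Si](C)(C)C(C)(C)C)[C@H]2O[Si](CC)(CC)CC
F3 | step 23 | cycloheptene triol (free C5–OH, C8–OH, C12–OH) | C[C@]12[C@@H](O[Si](C)(C)C(C)(C)C)CC=C(C)C[C@@]1(O)[C@@H](CCO)[C@H](O[Si](C)(C)C(C)(C)C)[C@H]2O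
F4 | step 23 | cycloheptene C12 TES ether | C[C@]12[C@@H](O[Si](C)(C)C(C)(C)C)CC=C(C)C[C@@]1(O)[C@@H](CCO[Si](CC)(CC)CC)[C@H](O[Si](C)(C)C(C)(C)C)[C@H]2O
F5 | step 23 | olefinic hydroxy mesylate | C[C@]12[C@@H](O[Si](C)(C)C(C)(C)C)CC=C(C)C[C@@]1(O)[C@@H](CCO[Si](CC)(CC)CC)[C@H](O[Si](C)(C)C(C)(C)C)[C@H]2OS(C)(=O)=O
F6 | step 23 | (1(10)Z,4Z)-cyclodecadienone | O=C1C/C(C)=C\C[C@H](O[Si](C)(C)C(C)(C)C)/C(C)=C\[C@@H](O[Si](C)(C)C(C)(C)C)[C@@H]1CCO[Si](CC)(CC)CC
F7 | step 23 | (8R)-cyclodecadienol | O[C@@H]1C/C(C)=C\C[C@H](O[Si](C)(C)C(C)(C)C)/C(C)=C\[C@@H](O[Si](C)(C)C(C)(C)C)[C@@H]1CCO[Si](CC)(CC)CC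
F8 | step 10 | 2-iodoenone (iodine on C7) | C/C=C/[C@@]1(C)C(=O)C(I)=C[C@H]1O[Si](CC)(CC)CC
F9 | step 10 | 2-substituted enone (tert-butyl acetate arm on C7) | C/C=C/[C@@]1(C)C(=O)C(CC(=O)OC(C)(C)C)=C[C@H]1O[Si](CC)(CC)CC
F10 | step 10 | trans C6 boronate of the C7-alkylated ketone | C/C=C/[C@@]1(C)C(=O)[C@@H](CC(=O)OC(C)(C)C)[C@H](B2OC(C)(C)C(C)(C)O2)[C@H]1O[Si](CC)(CC)CC
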